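**Strategy.** The pyrrole ring of the target is disconnected at N1–C7a and C3–C3a, two bonds on neighbouring carbons of the benzene ring, with C3a flanked by C4–Br. That pattern maps onto 3,5-dibromobenzyne. The sulfonamide nitrogen of an N-tosylglycine methyl ester adds to the aryne carbon remote from bromine, and the aryl anion formed beside bromine acylates itself on the ester. This gives the five-membered ring as a 4,6-dibromoindolin-3-one in one operation. The aryne precursor is a 2-(trimethylsilyl)aryl triflate made in one flask from symmetric 2,4,6-tribromophenol. Reduction, dehydration, C3 bromination and detosylation then complete the target.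

Key step: step 3

Assumption: the one-flask silylation/exchange/triflation is counted as one step because nothing is purified between its stages, and 12 is carried as a racemate because its only stereocentre is removed in step 5.

**Step 1**
Reactants: 1 glycine methyl ester hydrochloride; 2 4-toluenesulfonyl chloride
Product: 3 methyl N-tosylglycinate
Conditions: Et3N (2.2 equiv), CH2Cl2, 0 °C to rt
Reagents that add atoms: none
Why: N-Sulfonylation of the amine freed by Et3N (sulfonamide formation of the Hinsberg type) should stop at mono-tosylation because the N–H sulfonamide product is a much poorer nucleophile than the amine.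

**Step 2**
Reactants: 4 2,4,6-tribromophenol
Product: 8 2,4-dibromo-6-(trimethylsilyl)phenyl trifluoromethanesulfonate, via trimethylsilyl ether 5 (not isolated), via aryllithium 6 (not isolated), via lithium phenoxide 7 (not isolated)
Conditions: HMDS, THF, 70 °C, then volatiles removed in vacuo; n-BuLi (1.05 equiv), THF, −100 to −80 °C; Tf2O, −100 to −80 °C
Reagents that add atoms: hexamethyldisilazane C[Si](C)(C)N[Si](C)(C)C; trifluoromethanesulfonic anhydride O=S(=O)(OS(=O)(=O)C(F)(F)F)C(F)(F)F
Why: This is the established one-flask route to 2-silylaryl triflates, namely O-silylation, bromine–lithium exchange at one of the two equivalent bromines ortho to the silyloxy group (favoured over the para bromine by oxygen coordination and inductive stabilisation of the ortho carbanion), a 1,3 O-to-C silyl shift (retro-Brook rearrangement) to the phenoxide and O-triflation, with the remaining bromines meta to lithium so that no aryne can form at this stage.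

**Step 3**
Reactants: 8 2,4-dibromo-6-(trimethylsilyl)phenyl trifluoromethanesulfonate; 3 methyl N-tosylglycinate
Product: 11 4,6-dibromo-1-tosylindolin-3-one, via 3,5-dibromobenzyne 9 (not isolated), via aryl anion 10 (not isolated)
Conditions: 3 (1.1 equiv) pre-stirred with CsF (4 equiv), THF, 65 °C, slow addition of 8
Reagents that add atoms: none
Why: Fluoride attacks silicon of 8, triflate departs and aryne 9 forms; the sulfonamide anion of 3 (Cs+ counter-ion) adds through nitrogen to the aryne carbon remote from the flanking bromine (N1–C7a), and the aryl anion 10, now ortho to that bromine, attacks the ester carbonyl and expels methoxide (C3–C3a). The closest known reaction type is the aryne amination–acylation annulation of N-sulfonyl α-amino esters and of methyl anthranilates, a formal insertion of the aryne between N–H and the acyl carbon. The one ring closes in a 5-exo-trig mode, the ester C=O being the exocyclic trigonal acceptor, and no stereocentre is created. The step needs regioselective addition to the unsymmetrical aryne, which the bromine next to the triple bond should secure: it distorts the aryne so that the carbon meta to bromine is the more electrophilic one, and it stabilises the developing carbanion inductively at the carbon beside C–Br. The step also needs acylation to outrun protonation of 10 or its loss of bromide, which the five-membered transition state, prior conversion of the N–H into its anion by excess CsF, the poorly proton-donating THF and a low stationary aryne concentration should favour.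

**Step 4**
Reactants: 11 4,6-dibromo-1-tosylindolin-3-one
Product: 12 4,6-dibromo-1-tosylindolin-3-ol (racemic)
Conditions: NaBH4, THF/MeOH, 0 °C
Reagents that add atoms: none
Why: Borohydride reduction of the aryl ketone (nucleophilic hydride addition) should leave the aryl bromides and the sulfonamide untouched, and the C3 carbinol centre, formed as a racemate without control, is erased again in step 5.

**Step 5**
Reactants: 12 4,6-dibromo-1-tosylindolin-3-ol
Product: 13 4,6-dibromo-1-tosylindole
Conditions: TsOH·H2O (10 mol %), toluene, 80 °C
Reagents that add atoms: none
Why: Acid-catalysed dehydration (E1 through the benzylic C3 cation, then loss of a C2 proton) is driven by aromatisation of the five-membered ring to the indole.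

**Step 6**
Reactants: 13 4,6-dibromo-1-tosylindole
Product: 14 3,4,6-tribromo-1-tosylindole
Conditions: Br2 (1.1 equiv), CH2Cl2, 0 °C to rt, dark
Reagents that add atoms: bromine BrBr
Why: Electrophilic aromatic substitution (halogenation) should occur at C3, the nucleophilic terminus of the enamide-like N1–C2=C3 unit of an N-sulfonylindole, while the tosyl group damps the reactivity of C2 and nitrogen and so guards against over-bromination.

**Step 7**
Reactants: 14 3,4,6-tribromo-1-tosylindole
Product: 15 3,4,6-tribromoindole
Conditions: Cs2CO3 (3 equiv), THF/MeOH (2:1), rt
Reagents that add atoms: none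
Why: Methoxide generated by Cs2CO3 attacks sulfur and expels the indolide (base-mediated N-desulfonylation by methanolysis), a leaving group made good by three bromines, and the aryl and C3 bromides are inert to these mild conditions.

**Compound list**
1 | glycine methyl ester hydrochloride | COC(=O)CN.Cl | starting material
2 | 4-toluenesulfonyl chloride | Cc1ccc(cc1)S(Cl)(=O)=O | starting material
3 | methyl N-tosylglycinate | COC(=O)CNS(=O)(=O)c1ccc(C)cc1 | intermediate
4 | 2,4,6-tribromophenol | Oc1c(Br)cc(Br)cc1Br | starting material
5 | trimethyl(2,4,6-tribromophenoxy)silane | C[Si](C)(C)Oc1c(Br)cc(Br)cc1Br | intermediate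
6 | [3,5-dibromo-2-(trimethylsilyloxy)phenyl]lithium | [Li]c1cc(Br)cc(Br)c1O[Si](C)(C)C | intermediate
7 | lithium 2,4-dibromo-6-(trimethylsilyl)phenoxide | [Li+].[O-]c1c(Br)cc(Br)cc1[Si](C)(C)C | intermediate
8 | 2,4-dibromo-6-(trimethylsilyl)phenyl trifluoromethanesulfonate | C[Si](C)(C)c1cc(Br)cc(Br)c1OS(=O)(=O)C(F)(F)F | intermediate
9 | 3,5-dibromobenzyne (3,5-dibromo-1,2-didehydrobenzene) | BrC1=CC(Br)=CC#C1 | intermediate
10 | cesium 2,4-dibromo-6-[(2-methoxy-2-oxoethyl)(tosyl)amino]phenide | COC(=O)CN(C1=CC(Br)=CC(Br)=[C-]1)S(=O)(=O)c1ccc(C)cc1.[Cs+] | intermediate
11 | 4,6-dibromo-1-tosylindolin-3-one | Cc1ccc(cc1)S(=O)(=O)N1CC(=O)c2c(Br)cc(Br)cc21 | intermediate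
12 | 4,6-dibromo-1-tosylindolin-3-ol (racemic) | Cc1ccc(cc1)S(=O)(=O)N1CC(O)c2c(Br)cc(Br)cc21 | intermediate
13 | 4,6-dibromo-1-tosylindole | Cc1ccc(cc1)S(=O)(=O)n1ccc2c(Br)cc(Br)cc21 | intermediate
14 | 3,4,6-tribromo-1-tosylindole | Cc1ccc(cc1)S(=O)(=O)n1cc(Br)c2c(Br)cc(Br)cc21 | intermediate
15 | 3,4,6-tribromoindole | Brc1cc(Br)c2c(Br)c[nH]c2c1 | target

**Step count.** Total: 7 steps. Longest linear sequence: 6 steps (4 to 15 through steps 2–7).

**Steps most likely to fail**

1. Step 3. The aryl anion may be protonated before it reaches the ester, or it may lose the neighbouring bromide. The enolisable product may also be arylated again or degraded under the basic fluoride conditions. The fallback sets out from 8 and 2 and returns at 13; it replaces the anionic acylation by aryne N-arylation followed by an electrophilic ring closure. Tosylation of commercial aminoacetaldehyde dimethyl acetal with 2 (Et3N, CH2Cl2) should give N-(2,2-dimethoxyethyl)-4-methylbenzenesulfonamide F1. Treating 8 with CsF in MeCN at rt in the presence of F1 should give N–H insertion into aryne 9, where protonation of the aryl anion is now the wanted outcome. With the same bromine-controlled regiochemistry this gives N-(3,5-dibromophenyl)-N-(2,2-dimethoxyethyl)-4-methylbenzenesulfonamide F2. TiCl4 in toluene at 100 °C should then close the ring by intramolecular Friedel–Crafts-type attack of the oxocarbenium ion on either of the two equivalent positions ortho to nitrogen, and loss of methanol gives 13 (an N-sulfonylanilinoacetal indole synthesis). This bypasses 11 and 12.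

2. Step 2. Exchange may occur at the para bromine, the silyl shift may be incomplete or intermolecular, or the aryllithium may be butylated. The fallback sets out from 4 and returns at 8; it separates C-silylation from any migration. Protection with chloromethyl methyl ether and i-Pr2NEt should give 1,3,5-tribromo-2-(methoxymethoxy)benzene F3. Treatment with n-BuLi in toluene/Et2O at −78 °C should give chelation-directed exchange at an ortho bromine to [3,5-dibromo-2-(methoxymethoxy)phenyl]lithium F4. Quenching with Me3SiCl should give [3,5-dibromo-2-(methoxymethoxy)phenyl]trimethylsilane F5. Mild acetal cleavage (catalytic HCl, MeOH, rt) should give 2,4-dibromo-6-(trimethylsilyl)phenol F6. Tf2O and pyridine in CH2Cl2 at 0 °C should then give 8.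

3. Step 6. Substitution at C3 may be sluggish on the N-sulfonylated, doubly brominated ring with a peri bromine at C4, and forcing may cause unselective bromination. The fallback sets out from 13 and returns at 15; it inverts the order so that the far more nucleophilic free indole is brominated. Cs2CO3 in THF/MeOH should give 4,6-dibromoindole F7, and N-bromosuccinimide (1.0 equiv) in DMF at 0 °C should then brominate C3 to give 15.

**Further compounds**
F1 | step 3 | N-(2,2-dimethoxyethyl)-4-methylbenzenesulfonamide | COC(OC)CNS(=O)(=O)c1ccc(C)cc1
F2 | step 3 | N-(3,5-dibromophenyl)-N-(2,2-dimethoxyethyl)-4-methylbenzenesulfonamide | COC(OC)CN(c1cc(Br)cc(Br)c1)S(=O)(=O)c1ccc(C)cc1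
F3 | step 2 | 1,3,5-tribromo-2-(methoxymethoxy)benzene | COCOc1c(Br)cc(Br)cc1Br
F4 | step 2 | [3,5-dibromo-2-(methoxymethoxy)phenyl]lithium | [Li]c1cc(Br)cc(Br)c1OCOC
F5 | step 2 | [3,5-dibromo-2-(methoxymethoxy)phenyl]trimethylsilane | COCOc1c(Br)cc(Br)cc1[Si](C)(C)C
F6 | step 2 | 2,4-dibromo-6-(trimethylsilyl)phenol | Oc1c(Br)cc(Br)cc1[Si](C)(C)C
F7 | step 6 | 4,6-dibromoindole | Brc1cc(Br)c2cc[nH]c2c1
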